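**Plan**

- Labels: ring A is the sulfated phenyl ring, numbered so that carbon 1 bears the ether oxygen, carbon 3 the sulfate and carbon 5 the free hydroxyl. Ring B is the 2,6-dihydroxy-4-(sulfooxy)phenoxy ring, with carbon 1 on the ether oxygen.
- Retrosynthesis: the two S-O bonds and the three O-benzyl bonds are cut first. Ring A is then cut between carbons 2 and 3 and between carbons 1 and 6 into 3-(benzyloxy)cyclobutenone and the ethynyl ether of the ring B phenol. The bond between carbons 3 and 4 is the one closed by electrocyclisation.
- The ethynyl ether goes back to the ring B phenol and trichloroethylene. The phenol goes back through a Baeyer-Villiger cut at carbon 4 of ring B to 3,4,5-trihydroxybenzaldehyde.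
- Enabling feature: ring A has three mutually meta oxygens that all differ (aryloxy, sulfate, hydroxyl). This is the pattern produced when a 3-alkoxy vinylketene (two oxygens) combines with an ynol ether (the third).
- Forward: ring B is present from the start and is dressed first. Ring A is built last, directly on the ether oxygen. Methoxymethyl removal, double sulfation and hydrogenolysis follow.
- Stereochemistry: the target has no stereocentre. The only geometric element on the way, the (E)-dichlorovinyl ether, is erased one step later.

Key step: step 9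

Remark on the chemistry: the aryl hydrogen sulfates 21 and 22 are written as free acids, as in the target formula. They would be carried as sodium salts, and 22 would be set free on a cold sulfonic acid resin directly before isolation, because free aryl hydrogen sulfates hydrolyse on standing. 3,4,5-Trihydroxybenzaldehyde, trichloroethylene and cyclobutane-1,3-dione are taken as purchased compounds.

**Route**

Step 1
Reactants: 1 3,4,5-trihydroxybenzaldehyde
Product: 2 4-(allyloxy)-3,5-dihydroxybenzaldehyde
Conditions: allyl bromide (1.05 equiv), NaHCO3 (1.2 equiv), NaI (cat.), DMF, 40 °C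
Reagents that add atoms: allyl bromide, C=CCBr
Why: Williamson etherification under a weak base, in which only the 4-hydroxyl (para to the formyl group and the most acidic) is ionised, so monoallylation at the 4-oxygen is expected, as in the known selective 4-O-alkylation of gallate-type triols.

Step 2
Reactants: 2 4-(allyloxy)-3,5-dihydroxybenzaldehyde
Product: 3 4-(allyloxy)-3,5-bis(benzyloxy)benzaldehyde
Conditions: BnBr (2.4 equiv), K2CO3 (3 equiv), DMF, rt
Reagents that add atoms: benzyl bromide, BrCc1ccccc1
Why: Williamson etherification of the two remaining phenols; the allyl ether and the aldehyde are inert to carbonate and benzyl bromide.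

Step 3
Reactants: 3 4-(allyloxy)-3,5-bis(benzyloxy)benzaldehyde
Product: 5 4-(allyloxy)-3,5-bis(benzyloxy)phenol, via aryl formate 4 (not isolated)
Conditions: mCPBA (1.3 equiv), CH2Cl2, 0 °C to rt; NaHCO3 wash; then K2CO3 (cat.), MeOH, rt
Reagents that add atoms: 3-chloroperoxybenzoic acid (mCPBA), O=C(OO)c1cccc(Cl)c1
Why: Baeyer-Villiger oxidation in which the electron-rich trialkoxyaryl group migrates to give the aryl formate, which is then methanolysed to the phenol; the monosubstituted allyl alkene should be epoxidised far more slowly than the aldehyde is oxidised.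

Step 4
Reactants: 5 4-(allyloxy)-3,5-bis(benzyloxy)phenol
Product: 6 2-(allyloxy)-1,3-bis(benzyloxy)-5-(methoxymethoxy)benzene
Conditions: MOMCl (1.5 equiv), iPr2NEt (2 equiv), CH2Cl2, 0 °C to rt
Reagents that add atoms: chloromethyl methyl ether, COCCl
Why: O-alkylation of an unhindered phenol with chloromethyl methyl ether (methoxymethyl protection), which caps the future sulfate oxygen of ring B with a group that survives base, butyllithium at low temperature and heat.

Step 5
Reactants: 6 2-(allyloxy)-1,3-bis(benzyloxy)-5-(methoxymethoxy)benzene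
Product: 7 2,6-bis(benzyloxy)-4-(methoxymethoxy)phenol
Conditions: Pd(PPh3)4 (3 mol %), morpholine (3 equiv), degassed THF, rt
Reagents that add atoms: none
Why: Tsuji-Trost-type deallylation, in which zerovalent palladium ionises the aryl allyl ether to a π-allyl complex and morpholine captures the allyl group; benzyl and methoxymethyl ethers are untouched.

Step 6
Reactants: 7 2,6-bis(benzyloxy)-4-(methoxymethoxy)phenol; 8 trichloroethylene
Product: 9 1,3-bis(benzyloxy)-2-{[(E)-1,2-dichloroethenyl]oxy}-5-(methoxymethoxy)benzene
Conditions: trichloroethylene (1.5 equiv), K2CO3 (1.5 equiv), DMF, 70 °C, argon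
Reagents that add atoms: trichloroethylene (compound 8), ClC=C(Cl)Cl
Why: Base-mediated addition of the phenoxide to dichloroacetylene formed in situ from trichloroethylene (the dichlorovinyl ether route to ynol ethers); anti addition gives the (E) isomer, the hindered phenoxide only has to attack a linear alkyne, and the geometry is erased in the next step.

Step 7
Reactants: 9 1,3-bis(benzyloxy)-2-{[(E)-1,2-dichloroethenyl]oxy}-5-(methoxymethoxy)benzene
Product: 12 1,3-bis(benzyloxy)-2-(ethynyloxy)-5-(methoxymethoxy)benzene, via chloroalkynyl ether 10 (not isolated), via lithium acetylide 11 (not isolated)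
Conditions: n-BuLi (2.3 equiv), Et2O, -78 to -40 °C; then MeOH, -78 °C; cold work-up, used at once
Reagents that add atoms: none
Why: Double dehydrochlorination-type sequence known for dichlorovinyl ethers, in which deprotonation and chloride loss give the chloroalkyne, chlorine-lithium exchange gives the lithium acetylide and low-temperature protonation gives the terminal ynol ether; at -78 °C ortho-lithiation beside the ether groups should not compete.

Step 8
Reactants: 13 cyclobutane-1,3-dione
Product: 14 3-(benzyloxy)cyclobut-2-en-1-one
Conditions: BnBr (1.1 equiv), Ag2O (0.6 equiv), MeCN, 0 °C to rt, dark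
Reagents that add atoms: benzyl bromide, BrCc1ccccc1
Why: Ag2O-mediated O-alkylation of a strongly acidic enolised 1,3-dione (a vinylogous carboxylic acid), in which the cation-like benzyl electrophile is taken by the oxygen terminus of the ambident anion, the same mode as the Ag2O alkylation of squaric and tetronic acids.

Step 9
Reactants: 12 1,3-bis(benzyloxy)-2-(ethynyloxy)-5-(methoxymethoxy)benzene; 14 3-(benzyloxy)cyclobut-2-en-1-one
Product: 19 3-(benzyloxy)-5-[2,6-bis(benzyloxy)-4-(methoxymethoxy)phenoxy]phenol, via vinylketene 15 (not isolated), via vinylcyclobutenone 16 (not isolated), via dienylketene 17 (not isolated), via cyclohexadienone 18 (not isolated)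
Conditions: 12 (1.0 equiv), 14 (1.5 equiv), toluene (0.2 M), 80 °C then 110 °C, argon, sealed tube; then K2CO3 (cat.), MeOH, rt, to release any phenol acylated by a ketene
Reagents that add atoms: none
Why: Danheiser benzannulation: cyclobutenone 14 opens by four-electron electrocyclic ring opening to vinylketene 15, whose carbonyl carbon is attacked by the nucleophilic terminal carbon of ynol ether 12 in a (2+2) cycloaddition that forms the ring A bonds between carbons 2 and 3 and between carbons 1 and 6 and gives cyclobutenone 16. A second four-electron opening gives dienylketene 17, and ring A closes by 6π electrocyclisation of the ketene carbon (carbon 3) onto the methylene terminus (carbon 4), after which dienone 18 tautomerises to phenol 19. The closest known reactions are the benzannulations of cyclobutenones with alkoxy- and siloxyalkynes. No stereocentre is formed; the sp3 carbon of 16 is transient and racemic. The step needs regioselectivity in the ketene-alkyne cycloaddition, and the polarisation of the ynol ether by its oxygen secures it, so the aryloxy carbon ends meta to the new hydroxyl and the benzyloxy carbon (carbon 3 of the cyclobutenone) ends meta to both. The aryl ynol ether has no hydrogen placed for retro-ene loss of ketene, and all ring B oxygens are capped so that no phenol of the precursor intercepts the ketenes.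

Step 10
Reactants: 19 3-(benzyloxy)-5-[2,6-bis(benzyloxy)-4-(methoxymethoxy)phenoxy]phenol
Product: 20 3-(benzyloxy)-5-[2,6-bis(benzyloxy)-4-hydroxyphenoxy]phenol
Conditions: HCl (cat., 0.5 M in MeOH), MeOH/THF, 40 °C
Reagents that add atoms: none
Why: Acid-catalysed acetal exchange (methoxymethyl ether cleavage), in which methanol traps the methoxymethyl cation as dimethoxymethane before it can alkylate the electron-rich rings; benzyl ethers and the diaryl ether are stable.

Step 11
Reactants: 20 3-(benzyloxy)-5-[2,6-bis(benzyloxy)-4-hydroxyphenoxy]phenol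
Product: 21 3-(benzyloxy)-5-[2,6-bis(benzyloxy)-4-(sulfooxy)phenoxy]phenyl hydrogen sulfate
Conditions: SO3·pyridine (6 equiv), pyridine, 45 °C; NaHCO3 work-up
Reagents that add atoms: sulfur trioxide pyridine complex, O=S(=O)=O.c1ccncc1
Why: O-sulfation of phenols with the SO3-pyridine complex; both free hydroxyls (ring A carbon 3 and ring B carbon 4) are unhindered, and the mild complex should not sulfonate ring carbons.

Step 12
Reactants: 21 3-(benzyloxy)-5-[2,6-bis(benzyloxy)-4-(sulfooxy)phenoxy]phenyl hydrogen sulfate
Product: 22 3-[2,6-dihydroxy-4-(sulfooxy)phenoxy]-5-hydroxyphenyl hydrogen sulfate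
Conditions: H2 (1 atm), 10% Pd/C, MeOH/H2O, rt; then sulfonic acid ion-exchange resin (H+ form), 0 °C
Reagents that add atoms: none
Why: Catalytic hydrogenolysis of the three benzyl ethers; aryl sulfate monoesters (as their salts) and the diaryl ether are inert to hydrogen over Pd/C.

**Compound list**

1 | 3,4,5-trihydroxybenzaldehyde | O=Cc1cc(O)c(O)c(O)c1 | starting material
2 | 4-(allyloxy)-3,5-dihydroxybenzaldehyde | C=CCOc1c(O)cc(C=O)cc1O | intermediate
3 | 4-(allyloxy)-3,5-bis(benzyloxy)benzaldehyde | C=CCOc1c(OCc2ccccc2)cc(C=O)cc1OCc1ccccc1 | intermediate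
4 | 4-(allyloxy)-3,5-bis(benzyloxy)phenyl formate | C=CCOc1c(OCc2ccccc2)cc(OC=O)cc1OCc1ccccc1 | intermediate
5 | 4-(allyloxy)-3,5-bis(benzyloxy)phenol | C=CCOc1c(OCc2ccccc2)cc(O)cc1OCc1ccccc1 | intermediate
6 | 2-(allyloxy)-1,3-bis(benzyloxy)-5-(methoxymethoxy)benzene | C=CCOc1c(OCc2ccccc2)cc(OCOC)cc1OCc1ccccc1 | intermediate
7 | 2,6-bis(benzyloxy)-4-(methoxymethoxy)phenol | Oc1c(OCc2ccccc2)cc(OCOC)cc1OCc1ccccc1 | intermediate
8 | trichloroethylene | ClC=C(Cl)Cl | starting material
9 | 1,3-bis(benzyloxy)-2-{[(E)-1,2-dichloroethenyl]oxy}-5-(methoxymethoxy)benzene | Cl/C=C(/Cl)Oc1c(OCc2ccccc2)cc(OCOC)cc1OCc1ccccc1 | intermediate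
10 | 1,3-bis(benzyloxy)-2-[(chloroethynyl)oxy]-5-(methoxymethoxy)benzene | ClC#COc1c(OCc2ccccc2)cc(OCOC)cc1OCc1ccccc1 | intermediate
11 | lithium [2,6-bis(benzyloxy)-4-(methoxymethoxy)phenoxy]ethynide | [Li]C#COc1c(OCc2ccccc2)cc(OCOC)cc1OCc1ccccc1 | intermediate
12 | 1,3-bis(benzyloxy)-2-(ethynyloxy)-5-(methoxymethoxy)benzene | C#COc1c(OCc2ccccc2)cc(OCOC)cc1OCc1ccccc1 | intermediate
13 | cyclobutane-1,3-dione | O=C1CC(=O)C1 | starting material
14 | 3-(benzyloxy)cyclobut-2-en-1-one | O=C1C=C(OCc2ccccc2)C1 | intermediate
15 | 3-(benzyloxy)buta-1,3-dien-1-one | O=C=CC(=C)OCc1ccccc1 | intermediate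
16 | 3-[2,6-bis(benzyloxy)-4-(methoxymethoxy)phenoxy]-4-[1-(benzyloxy)ethenyl]cyclobut-2-en-1-one (racemic) | O=C1C=C(Oc2c(OCc3ccccc3)cc(OCOC)cc2OCc2ccccc2)C1C(=C)OCc1ccccc1 | intermediate
17 | (3E)-5-(benzyloxy)-3-[2,6-bis(benzyloxy)-4-(methoxymethoxy)phenoxy]hexa-1,3,5-trien-1-one | O=C=C/C(Oc1c(OCc2ccccc2)cc(OCOC)cc1OCc1ccccc1)=C\C(=C)OCc1ccccc1 | intermediate
18 | 5-(benzyloxy)-3-[2,6-bis(benzyloxy)-4-(methoxymethoxy)phenoxy]cyclohexa-2,4-dien-1-one | O=C1C=C(Oc2c(OCc3ccccc3)cc(OCOC)cc2OCc2ccccc2)C=C(OCc2ccccc2)C1 | intermediate
19 | 3-(benzyloxy)-5-[2,6-bis(benzyloxy)-4-(methoxymethoxy)phenoxy]phenol | Oc1cc(OCc2ccccc2)cc(Oc2c(OCc3ccccc3)cc(OCOC)cc2OCc2ccccc2)c1 | intermediate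
20 | 3-(benzyloxy)-5-[2,6-bis(benzyloxy)-4-hydroxyphenoxy]phenol | Oc1cc(OCc2ccccc2)cc(Oc2c(OCc3ccccc3)cc(O)cc2OCc2ccccc2)c1 | intermediate
21 | 3-(benzyloxy)-5-[2,6-bis(benzyloxy)-4-(sulfooxy)phenoxy]phenyl hydrogen sulfate | O=S(=O)(O)Oc1cc(OCc2ccccc2)cc(Oc2c(OCc3ccccc3)cc(OS(=O)(=O)O)cc2OCc2ccccc2)c1 | intermediate
22 | 3-[2,6-dihydroxy-4-(sulfooxy)phenoxy]-5-hydroxyphenyl hydrogen sulfate | O=S(=O)(O)Oc1cc(O)cc(Oc2c(O)cc(OS(=O)(=O)O)cc2O)c1 | target

**Step count and risks**

Total step count: 12. Longest linear sequence: 11 steps (steps 1 to 7 and 9 to 12); step 8 is a one-step branch.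

Steps most likely to fail:

1. Step 9. The bimolecular ketene-alkyne cycloaddition may lose out to oligomerisation of the terminal aryl ynol ether and to dimerisation of the vinylketene. The phenol being formed may also be acylated by ketene intermediates, so the cascade may not run cleanly to the phenol. The fallback sets out from phenol 7 and joins a ready-made ring A to the ether oxygen by coupling instead of building ring A on it. Commercial 5-bromobenzene-1,3-diol is monobenzylated (BnBr, K2CO3, acetone) to 3-(benzyloxy)-5-bromophenol F1. Its remaining hydroxyl is capped with MOMCl and iPr2NEt to give 1-(benzyloxy)-3-bromo-5-(methoxymethoxy)benzene F2. An Ullmann diaryl ether coupling of 7 with the bromide (CuI, picolinic acid, K3PO4, DMSO, 90 °C) should give 1,3-bis(benzyloxy)-2-[3-(benzyloxy)-5-(methoxymethoxy)phenoxy]-5-(methoxymethoxy)benzene F3. Acid in methanol then removes both methoxymethyl groups, and the route is rejoined at diol 20.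

2. Step 7. The terminal ynol ether may be lost to hydration or oligomerisation during quench, concentration and handling, and ring lithiation beside the ether groups may erode the material if the temperature rises. The fallback sets out from dichlorovinyl ether 9. The lithium acetylide is generated as before but quenched with Me3SiCl, which should give the more robust {[2,6-bis(benzyloxy)-4-(methoxymethoxy)phenoxy]ethynyl}trimethylsilane F4. Benzannulation of this silyl ynol ether with cyclobutenone 14 under the conditions of step 9 would place the silyl group on the ring A carbon between the aryloxy and hydroxyl carbons. The expected product is 5-(benzyloxy)-3-[2,6-bis(benzyloxy)-4-(methoxymethoxy)phenoxy]-2-(trimethylsilyl)phenol F5. HCl in methanol then effects ipso-protodesilylation of the very electron-rich ring together with methoxymethyl cleavage, and the route is rejoined at diol 20.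

3. Step 8. The ambident dione anion may be benzylated at carbon 2 instead of oxygen, and the strained ring may be opened by nucleophiles, so O-selectivity and mass balance may be poor. The fallback sets out from dione 13 and moves the bond formation from the benzylic carbon to the ring carbon. Oxalyl chloride with catalytic DMF in CH2Cl2 converts 13 into the vinylogous acid chloride 3-chlorocyclobut-2-en-1-one F6. Addition-elimination of benzyl alcohol with Et3N at 0 °C then gives cyclobutenone 14, where the route is rejoined; C-alkylation cannot occur in this mode.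

**Further compounds**

F1 | step 9 | 3-(benzyloxy)-5-bromophenol | Oc1cc(Br)cc(OCc2ccccc2)c1
F2 | step 9 | 1-(benzyloxy)-3-bromo-5-(methoxymethoxy)benzene | COCOc1cc(Br)cc(OCc2ccccc2)c1
F3 | step 9 | 1,3-bis(benzyloxy)-2-[3-(benzyloxy)-5-(methoxymethoxy)phenoxy]-5-(methoxymethoxy)benzene | COCOc1cc(OCc2ccccc2)cc(Oc2c(OCc3ccccc3)cc(OCOC)cc2OCc2ccccc2)c1
F4 | step 7 | {[2,6-bis(benzyloxy)-4-(methoxymethoxy)phenoxy]ethynyl}trimethylsilane | C[Si](C)(C)C#COc1c(OCc2ccccc2)cc(OCOC)cc1OCc1ccccc1
F5 | step 7 | 5-(benzyloxy)-3-[2,6-bis(benzyloxy)-4-(methoxymethoxy)phenoxy]-2-(trimethylsilyl)phenol | C[Si](C)(C)c1c(O)cc(OCc2ccccc2)cc1Oc1c(OCc2ccccc2)cc(OCOC)cc1OCc1ccccc1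
F6 | step 8 | 3-chlorocyclobut-2-en-1-one | O=C1C=C(Cl)C1
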